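**Strategy.** The butenolide (O1, C2 lactone carbonyl, C3 methoxy, C4 catechol, quaternary C5) is cut at C4–C5 and O1–C2. Because the exocyclic methylene on C5 is benzylic to the chroman arene and para to the chroman ring oxygen, it is carried through as an aryl ketone, so that the C5 precursor becomes a non-enolisable chromanyl 2,3-diketoester and its partner the Z-enol of a benzyl-protected methyl catechol-pyruvate. A single copper bis(oxazoline)-catalysed aldol-lactonisation should join the halves, close the butenolide and set C5; the surplus carbonyl is then removed by ionic hydrogenation.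

Key step: step 12

Remark (assumption): the (R,R)-(salen)MnCl catalyst is taken to give the (3R,4R)-epoxide, the sense established for 2,2-dimethylchromenes. C5 is R in 20–22 and S in 23–24 only because the CIP rank of the side-chain carbon drops when its carbonyl is removed; the spatial arrangement is the same throughout.

**Step 1**
Reactants: 1 methyl 4-hydroxybenzoate; 2 3-chloro-3-methylbut-1-yne
Product: 3 methyl 4-[(2-methylbut-3-yn-2-yl)oxy]benzoate
Conditions: CuCl2·2H2O (0.1 mol%), DBU, MeCN, 0 °C
Reagents that add atoms: none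
Why: Copper-catalysed O-propargylation of the phenoxide by the tertiary propargylic chloride (an SN1-like substitution through a copper-stabilised propargyl/allenyl cation) is the standard entry to aryl 1,1-dimethylpropargyl ethers and suits acidic, ester-bearing phenols.

**Step 2**
Reactants: 3 methyl 4-[(2-methylbut-3-yn-2-yl)oxy]benzoate
Product: 5 methyl 2,2-dimethyl-2H-chromene-6-carboxylate, via ortho-allenylphenol 4 (not isolated)
Conditions: N,N-diethylaniline, 190 °C
Reagents that add atoms: none
Why: Heating triggers an aromatic propargyl Claisen rearrangement to the ortho-allenylphenol, whose [1,5]-hydrogen shift and oxa-6π electrocyclisation close the pyran ring; both ortho positions are equivalent, so a single chromene should result.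

**Step 3**
Reactants: 5 methyl 2,2-dimethyl-2H-chromene-6-carboxylate
Product: 6 methyl (3R,4R)-3,4-epoxy-2,2-dimethylchroman-6-carboxylate
Conditions: (R,R)-(salen)MnCl = chloro[(R,R)-N,N'-bis(3,5-di-tert-butylsalicylidene)cyclohexane-1,2-diaminato]manganese (trivalent manganese, 4 mol%), 4-phenylpyridine N-oxide (0.2 equiv), aq NaOCl buffered to pH 11.3 (Na2HPO4), CH2Cl2, 0 °C
Reagents that add atoms: sodium hypochlorite, [Na+].[O-]Cl
Why: Jacobsen–Katsuki epoxidation, for which cis-olefins conjugated to an arene and flanked by a gem-dimethyl group are the best substrate class; the (R,R)-catalyst should deliver oxygen to the face that gives the (3R,4R)-epoxide, which fixes chroman C3.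

**Step 4**
Reactants: 6 methyl (3R,4R)-3,4-epoxy-2,2-dimethylchroman-6-carboxylate
Product: 7 methyl (3R)-3-hydroxy-2,2-dimethylchroman-6-carboxylate
Conditions: H2 (1 atm), 10% Pd/C, EtOAc, rt
Reagents that add atoms: none
Why: Heterogeneous hydrogenolysis cleaves only the benzylic C4–O bond of the epoxide, so the C3–O bond and its R configuration are untouched, and the benzoate ester and arene are inert at one atmosphere of hydrogen.

**Step 5**
Reactants: 7 methyl (3R)-3-hydroxy-2,2-dimethylchroman-6-carboxylate
Product: 8 methyl (3R)-3-(benzyloxy)-2,2-dimethylchroman-6-carboxylate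
Conditions: NaH, BnBr, n-Bu4NI (cat.), THF/DMF (4:1), 0 °C → rt
Reagents that add atoms: benzyl bromide, BrCc1ccccc1
Why: Williamson etherification of the sodium alkoxide (iodide catalysis helps the hindered neopentyl-like oxygen) installs a group that should survive base, KHSO5, Lewis acid and dilute TFA and leaves in the last step; the ester has no α-hydrogen and C3 cannot epimerise.

**Step 6**
Reactants: 8 methyl (3R)-3-(benzyloxy)-2,2-dimethylchroman-6-carboxylate
Product: 9 (3R)-3-(benzyloxy)-2,2-dimethylchroman-6-carboxylic acid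
Conditions: LiOH·H2O, THF/MeOH/H2O, 50 °C; then 1 M HCl
Reagents that add atoms: lithium hydroxide, [Li+].[OH-]
Why: Ordinary ester saponification by acyl–oxygen cleavage, to which the benzyl ether, the chroman ether and the stereocentre are inert.

**Step 7**
Reactants: 9 (3R)-3-(benzyloxy)-2,2-dimethylchroman-6-carboxylic acid; 10 methyl (triphenylphosphoranylidene)acetate
Product: 11 methyl 3-[(3R)-3-(benzyloxy)-2,2-dimethylchroman-6-yl]-3-oxo-2-(triphenylphosphoranylidene)propanoate
Conditions: EDCI (1.5 equiv), DMAP (0.2 equiv), CH2Cl2, 0 °C → rt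
Reagents that add atoms: none
Why: Carbodiimide activation of the acid and C-acylation of the stabilised ylide (the Wasserman route to masked vicinal tricarbonyls) should give a chromatography-stable acyl phosphorane in which the future central carbonyl is stored as C=P.

**Step 8**
Reactants: 11 methyl 3-[(3R)-3-(benzyloxy)-2,2-dimethylchroman-6-yl]-3-oxo-2-(triphenylphosphoranylidene)propanoate
Product: 13 methyl 3-[(3R)-3-(benzyloxy)-2,2-dimethylchroman-6-yl]-2,3-dioxopropanoate, via tricarbonyl hydrate 12 (not isolated)
Conditions: KHSO5 (as the triple salt 2KHSO5·KHSO4·K2SO4), THF/H2O, rt; then 4 Å MS, CH2Cl2, rt, used at once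
Reagents that add atoms: potassium peroxymonosulfate, [K+].[O-]S(=O)(=O)OO
Why: Oxidative cleavage of the acyl ylide C=P bond by peroxymonosulfate is the established unmasking of vicinal tricarbonyls; the gem-diol first formed is dehydrated over sieves just before use, and the benzyl ether and the acyl-deactivated arene are inert to KHSO5 at room temperature.

**Step 9**
Reactants: 14 3,4-bis(benzyloxy)benzaldehyde; 15 N-acetylglycine
Product: 16 (4Z)-4-[3,4-bis(benzyloxy)benzylidene]-2-methyl-1,3-oxazol-5(4H)-one
Conditions: Ac2O, NaOAc, 100 °C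
Reagents that add atoms: none
Why: Erlenmeyer–Plöchl azlactone synthesis, in which acetic anhydride cyclodehydrates N-acetylglycine to 2-methyloxazol-5(4H)-one and its acidic C4 condenses (Perkin-type) with the aldehyde to the thermodynamically preferred Z-arylidene azlactone without touching the benzyl ethers.

**Step 10**
Reactants: 16 (4Z)-4-[3,4-bis(benzyloxy)benzylidene]-2-methyl-1,3-oxazol-5(4H)-one
Product: 18 (2Z)-3-[3,4-bis(benzyloxy)phenyl]-2-hydroxyprop-2-enoic acid (enol form of the arylpyruvic acid), via acetamidocinnamic acid 17 (not isolated)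
Conditions: acetone/H2O, reflux; then 1 M HCl, 1,4-dioxane, 90 °C, Ar
Reagents that add atoms: water, O
Why: Hydrolytic opening of the azlactone followed by acid hydrolysis of the N-acyl enamine (C-protonation, water addition, loss of acetamide) should release the arylpyruvic acid, which rests as its conjugated Z-enol; dilute acid, moderate temperature and argon are chosen to spare the aryl benzyl ethers and the oxidisable enol.

**Step 11**
Reactants: 18 (2Z)-3-[3,4-bis(benzyloxy)phenyl]-2-hydroxyprop-2-enoic acid
Product: 19 methyl (2Z)-3-[3,4-bis(benzyloxy)phenyl]-2-hydroxyprop-2-enoate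
Conditions: DBU (1.0 equiv), MeI, DMF, 0 °C
Reagents that add atoms: iodomethane, CI
Why: SN2 O-methylation of the carboxylate formed with exactly one equivalent of amidine base; the acid is several pK units more acidic than the enol, so the enol hydroxyl should stay free and the product remains the Z-enol needed as donor.

**Step 12**
Reactants: 13 methyl 3-[(3R)-3-(benzyloxy)-2,2-dimethylchroman-6-yl]-2,3-dioxopropanoate; 19 methyl (2Z)-3-[3,4-bis(benzyloxy)phenyl]-2-hydroxyprop-2-enoate
Product: 21 methyl (2R)-2-{[(3R)-3-(benzyloxy)-2,2-dimethylchroman-6-yl]carbonyl}-3-[3,4-bis(benzyloxy)phenyl]-4-hydroxy-5-oxo-2,5-dihydrofuran-2-carboxylate (5-aroyl isotetronic acid), via open aldol adduct 20 (not isolated)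
Conditions: Cu(OTf)2 (10 mol%), t-Bu-box [2,2'-(propane-2,2-diyl)bis(4-tert-butyl-4,5-dihydrooxazole), 11 mol%; enantiomer matched to the required C5 configuration], 4 Å MS, CH2Cl2, −20 °C → rt, no added base
Reagents that add atoms: none
Why: Proposed new method: the divalent copper bis(oxazoline) dication should bind the central keto oxygen and the ester carbonyl of 13 in a five-membered chelate, the benzylic enol carbon of 19 (future C4) adds to the central carbonyl carbon (future C5) to give 20, and the tertiary copper alkoxide then acylates itself on the donor ester carbon (future C2) with loss of methanol, after which the α-keto lactone tautomerises to the conjugated C3 enol and makes the sequence irreversible. The closest known reaction types are chiral copper bis(oxazoline)-catalysed aldol and carbonyl-ene additions to pyruvates and to the central carbonyl of 2,3-diketoesters, the copper bis(oxazoline) pyruvate homo-aldol that ends in isotetronic acids, and the racemic base-mediated aldol-lactonisation of arylpyruvates; pairing an arylpyruvate enol with a vicinal tricarbonyl is new. The butenolide ring closes by 5-exo-trig attack of O1 on the ester carbonyl. C5 is controlled by the C2-symmetric ligand, whose tert-butyl groups, in the chosen enantiomer, should shield the re face of the chelated carbonyl so that si-face attack gives the drawn arrangement, while the transient C4 centre is erased by enolisation and the remote chroman C3 only makes any minor C5 epimer a separable diastereomer. The step needs donor/acceptor chemoselectivity and facial selectivity: 13 has no α-hydrogen and its doubly flanked central carbonyl is far more electrophilic than the small keto fraction of 19 or its own para-alkoxyaryl ketone, so only one pairing can occur, and the sieves take up water and the released methanol, which protects the cleavable aroyl–C5 bond.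

**Step 13**
Reactants: 21 5-aroyl isotetronic acid
Product: 22 methyl (2R)-2-{[(3R)-3-(benzyloxy)-2,2-dimethylchroman-6-yl]carbonyl}-3-[3,4-bis(benzyloxy)phenyl]-4-methoxy-5-oxo-2,5-dihydrofuran-2-carboxylate
Conditions: TMSCHN2 (1.2 equiv), toluene/MeOH (4:1), 0 °C; AcOH quench
Reagents that add atoms: trimethylsilyldiazomethane, C[Si](C)(C)C=[N+]=[N-]
Why: O-Methylation of the acidic isotetronic enol (a vinylogous carboxylic acid) by diazomethane generated in situ is neutral, which avoids the alkoxide-induced retro-Claisen loss of the aroyl group from C5; no other acidic hydroxyl is present.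

**Step 14**
Reactants: 22 3-methoxy-5-aroyl butenolide
Product: 23 methyl (2S)-2-{[(3R)-3-(benzyloxy)-2,2-dimethylchroman-6-yl]methyl}-3-[3,4-bis(benzyloxy)phenyl]-4-methoxy-5-oxo-2,5-dihydrofuran-2-carboxylate
Conditions: Et3SiH (5 equiv), TFA/CH2Cl2 (1:4), 0 °C → rt
Reagents that add atoms: none
Why: Ionic hydrogenation (ketone protonation, hydride transfer from silane, ionisation of the benzylic alcohol to a cation stabilised by the para chroman oxygen, second hydride transfer) should give the methylene while the electron-poor tetrasubstituted butenolide alkene, the esters and, in dilute TFA with silane as cation scavenger, the benzyl ethers are left alone; the quaternary C5 is untouched.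

**Step 15**
Reactants: 23 tribenzyl ether of the target
Product: 24 methyl (2S)-3-(3,4-dihydroxyphenyl)-2-{[(3R)-3-hydroxy-2,2-dimethylchroman-6-yl]methyl}-4-methoxy-5-oxo-2,5-dihydrofuran-2-carboxylate (CNP0289675.1)
Conditions: H2 (1 atm), 10% Pd/C, EtOAc/MeOH, rt
Reagents that add atoms: none
Why: Hydrogenolysis of the one alkyl and two aryl benzyl ethers over palladium on carbon frees the secondary alcohol and the catechol, whereas the tetrasubstituted conjugated butenolide double bond, the fully substituted C5–O1 bond and the chroman should resist hydrogenation at one atmosphere.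

**Compound list**
1 | methyl 4-hydroxybenzoate | COC(=O)c1ccc(O)cc1 | starting material
2 | 3-chloro-3-methylbut-1-yne | C#CC(C)(C)Cl | starting material
3 | methyl 4-[(2-methylbut-3-yn-2-yl)oxy]benzoate | COC(=O)c1ccc(OC(C)(C)C#C)cc1 | intermediate
4 | methyl 4-hydroxy-3-(3-methylbuta-1,2-dien-1-yl)benzoate (ortho-allenylphenol) | COC(=O)c1ccc(O)c(C=C=C(C)C)c1 | intermediate
5 | methyl 2,2-dimethyl-2H-chromene-6-carboxylate | COC(=O)c1ccc2c(c1)C=CC(C)(C)O2 | intermediate
6 | methyl (3R,4R)-3,4-epoxy-2,2-dimethylchroman-6-carboxylate | COC(=O)c1ccc2c(c1)[C@H]3O[C@H]3C(C)(C)O2 | intermediate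
7 | methyl (3R)-3-hydroxy-2,2-dimethylchroman-6-carboxylate | COC(=O)c1ccc2c(c1)C[C@@H](O)C(C)(C)O2 | intermediate
8 | methyl (3R)-3-(benzyloxy)-2,2-dimethylchroman-6-carboxylate | COC(=O)c1ccc2c(c1)C[C@@H](OCc3ccccc3)C(C)(C)O2 | intermediate
9 | (3R)-3-(benzyloxy)-2,2-dimethylchroman-6-carboxylic acid | OC(=O)c1ccc2c(c1)C[C@@H](OCc3ccccc3)C(C)(C)O2 | intermediate
10 | methyl (triphenylphosphoranylidene)acetate | COC(=O)C=P(c1ccccc1)(c1ccccc1)c1ccccc1 | starting material
11 | methyl 3-[(3R)-3-(benzyloxy)-2,2-dimethylchroman-6-yl]-3-oxo-2-(triphenylphosphoranylidene)propanoate | COC(=O)C(=P(c1ccccc1)(c1ccccc1)c1ccccc1)C(=O)c1ccc2c(c1)C[C@@H](OCc3ccccc3)C(C)(C)O2 | intermediate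
12 | methyl 3-[(3R)-3-(benzyloxy)-2,2-dimethylchroman-6-yl]-2,2-dihydroxy-3-oxopropanoate (tricarbonyl hydrate) | COC(=O)C(O)(O)C(=O)c1ccc2c(c1)C[C@@H](OCc3ccccc3)C(C)(C)O2 | intermediate
13 | methyl 3-[(3R)-3-(benzyloxy)-2,2-dimethylchroman-6-yl]-2,3-dioxopropanoate | COC(=O)C(=O)C(=O)c1ccc2c(c1)C[C@@H](OCc3ccccc3)C(C)(C)O2 | intermediate
14 | 3,4-bis(benzyloxy)benzaldehyde | O=Cc1ccc(OCc2ccccc2)c(OCc2ccccc2)c1 | starting material
15 | N-acetylglycine | CC(=O)NCC(=O)O | starting material
16 | (4Z)-4-[3,4-bis(benzyloxy)benzylidene]-2-methyl-1,3-oxazol-5(4H)-one | CC1=N/C(=C\c2ccc(OCc3ccccc3)c(OCc3ccccc3)c2)C(=O)O1 | intermediate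
17 | (2Z)-2-acetamido-3-[3,4-bis(benzyloxy)phenyl]prop-2-enoic acid | CC(=O)N/C(=C\c1ccc(OCc2ccccc2)c(OCc2ccccc2)c1)C(=O)O | intermediate
18 | (2Z)-3-[3,4-bis(benzyloxy)phenyl]-2-hydroxyprop-2-enoic acid | OC(=O)/C(O)=C/c1ccc(OCc2ccccc2)c(OCc2ccccc2)c1 | intermediate
19 | methyl (2Z)-3-[3,4-bis(benzyloxy)phenyl]-2-hydroxyprop-2-enoate | COC(=O)/C(O)=C/c1ccc(OCc2ccccc2)c(OCc2ccccc2)c1 | intermediate
20 | dimethyl (2R)-2-{[(3R)-3-(benzyloxy)-2,2-dimethylchroman-6-yl]carbonyl}-3-[3,4-bis(benzyloxy)phenyl]-2-hydroxy-4-oxopentanedioate (either configuration at C3) | COC(=O)[C@@](O)(C(C(=O)C(=O)OC)c1ccc(OCc2ccccc2)c(OCc2ccccc2)c1)C(=O)c1ccc2c(c1)C[C@@H](OCc3ccccc3)C(C)(C)O2 | intermediate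
21 | methyl (2R)-2-{[(3R)-3-(benzyloxy)-2,2-dimethylchroman-6-yl]carbonyl}-3-[3,4-bis(benzyloxy)phenyl]-4-hydroxy-5-oxo-2,5-dihydrofuran-2-carboxylate | COC(=O)[C@@]1(C(=O)c2ccc3c(c2)C[C@@H](OCc4ccccc4)C(C)(C)O3)OC(=O)C(O)=C1c1ccc(OCc2ccccc2)c(OCc2ccccc2)c1 | intermediate
22 | methyl (2R)-2-{[(3R)-3-(benzyloxy)-2,2-dimethylchroman-6-yl]carbonyl}-3-[3,4-bis(benzyloxy)phenyl]-4-methoxy-5-oxo-2,5-dihydrofuran-2-carboxylate | COC(=O)[C@@]1(C(=O)c2ccc3c(c2)C[C@@H](OCc4ccccc4)C(C)(C)O3)OC(=O)C(OC)=C1c1ccc(OCc2ccccc2)c(OCc2ccccc2)c1 | intermediate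
23 | methyl (2S)-2-{[(3R)-3-(benzyloxy)-2,2-dimethylchroman-6-yl]methyl}-3-[3,4-bis(benzyloxy)phenyl]-4-methoxy-5-oxo-2,5-dihydrofuran-2-carboxylate | COC(=O)[C@@]1(Cc2ccc3c(c2)C[C@@H](OCc4ccccc4)C(C)(C)O3)OC(=O)C(OC)=C1c1ccc(OCc2ccccc2)c(OCc2ccccc2)c1 | intermediate
24 | methyl (2S)-3-(3,4-dihydroxyphenyl)-2-{[(3R)-3-hydroxy-2,2-dimethylchroman-6-yl]methyl}-4-methoxy-5-oxo-2,5-dihydrofuran-2-carboxylate (CNP0289675.1) | COC(=O)[C@@]1(Cc2ccc3c(c2)C[C@@H](O)C(C)(C)O3)OC(=O)C(OC)=C1c1ccc(O)c(O)c1 | target

**Total step count:** 15 steps.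
**Longest linear sequence:** 12 steps (steps 1–8 and 12–15, from compound 1).

**Steps most likely to fail**

1. Step 12 (proposed new method). The copper may chelate the 1,2-diketone unit (aroyl and central carbonyl) instead of the keto ester unit, which presents the opposite face and would erode facial selectivity. Lactonisation may also lag so that the reversible aldol reverts, or released methanol may cleave the aroyl–C5 bond. The fallback uses known chemistry and omits the temporary ketone: the classical base-mediated crossed aldol-lactonisation of two arylpyruvate esters. It sets out from 8. LiAlH4 (THF, 0 °C) should give the benzylic alcohol F1, and MnO2 (CH2Cl2) the aldehyde F2. Erlenmeyer condensation with 15 (Ac2O, NaOAc) should give the azlactone F3, and hydrolysis as in step 10 the chromanyl pyruvic acid F4. DBU/MeI should give its methyl ester F5. F5 and 19 are then condensed with DBU (cat.) or K2CO3 in DMF; the crossed 5-benzyl isotetronic acid F6 is expected as a C5 epimer pair beside homodimers and is isolated by chromatography. O-Methylation with TMSCHN2 and chromatographic removal of the C5 epimer F7, a diastereomer because chroman C3 is fixed, returns to the route at 23.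

2. Step 14. Hydride delivery beside the quaternary C5 may be slow, so that the reduction stalls at the benzylic alcohol or its trifluoroacetate. The acid may also remove or shift aryl benzyl groups, or the lactone acyl may migrate to the transient benzylic hydroxyl. The fallback sets out from 22 and replaces ionic reduction by heterogeneous hydrogenolysis: H2, 10% Pd/C, EtOAc/AcOH with a trace of HClO4. This should reduce the para-alkoxyaryl ketone to the methylene and remove the three benzyl ethers in the same operation. It makes no compound outside the list (F0) and comes back to the route at 24.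

3. Step 10. Hot aqueous acid may partly remove the aryl benzyl ethers, and the free arylpyruvic acid may self-condense or oxidise in air. The fallback sets out from 14 and avoids both the acid and the free pyruvic acid. Horner–Wadsworth–Emmons olefination with methyl 2-[(tert-butyldimethylsilyl)oxy]-2-(dimethoxyphosphoryl)acetate (LiN(SiMe3)2, THF, −78 °C → rt) should give the silyl enol ether F8. Desilylation with CsF/AcOH in THF/MeOH frees the enol and comes back to the route at 19.

**Further compounds**
F1 | step 12 | [(3R)-3-(benzyloxy)-2,2-dimethylchroman-6-yl]methanol | OCc1ccc2c(c1)C[C@@H](OCc3ccccc3)C(C)(C)O2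
F2 | step 12 | (3R)-3-(benzyloxy)-2,2-dimethylchroman-6-carbaldehyde | O=Cc1ccc2c(c1)C[C@@H](OCc3ccccc3)C(C)(C)O2
F3 | step 12 | (4Z)-4-{[(3R)-3-(benzyloxy)-2,2-dimethylchroman-6-yl]methylidene}-2-methyl-1,3-oxazol-5(4H)-one | CC1=N/C(=C\c2ccc3c(c2)C[C@@H](OCc4ccccc4)C(C)(C)O3)C(=O)O1
F4 | step 12 | (2Z)-3-[(3R)-3-(benzyloxy)-2,2-dimethylchroman-6-yl]-2-hydroxyprop-2-enoic acid | OC(=O)/C(O)=C/c1ccc2c(c1)C[C@@H](OCc3ccccc3)C(C)(C)O2
F5 | step 12 | methyl (2Z)-3-[(3R)-3-(benzyloxy)-2,2-dimethylchroman-6-yl]-2-hydroxyprop-2-enoate | COC(=O)/C(O)=C/c1ccc2c(c1)C[C@@H](OCc3ccccc3)C(C)(C)O2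
F6 | step 12 | methyl 2-{[(3R)-3-(benzyloxy)-2,2-dimethylchroman-6-yl]methyl}-3-[3,4-bis(benzyloxy)phenyl]-4-hydroxy-5-oxo-2,5-dihydrofuran-2-carboxylate (C5 epimer pair) | COC(=O)C1(Cc2ccc3c(c2)C[C@@H](OCc4ccccc4)C(C)(C)O3)OC(=O)C(O)=C1c1ccc(OCc2ccccc2)c(OCc2ccccc2)c1
F7 | step 12 | C5 epimer of 23, methyl (2R)-2-{[(3R)-3-(benzyloxy)-2,2-dimethylchroman-6-yl]methyl}-3-[3,4-bis(benzyloxy)phenyl]-4-methoxy-5-oxo-2,5-dihydrofuran-2-carboxylate | COC(=O)[C@]1(Cc2ccc3c(c2)C[C@@H](OCc4ccccc4)C(C)(C)O3)OC(=O)C(OC)=C1c1ccc(OCc2ccccc2)c(OCc2ccccc2)c1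
F0 | step 14 | none | none
F8 | step 10 | methyl 3-[3,4-bis(benzyloxy)phenyl]-2-[(tert-butyldimethylsilyl)oxy]prop-2-enoate (E/Z mixture) | COC(=O)C(O[Si](C)(C)C(C)(C)C)=Cc1ccc(OCc2ccccc2)c(OCc2ccccc2)c1
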